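Numbering used throughout: ring atoms of the target are C1 (tertiary carbinol), C2 (acetoxy), C3 (benzoyloxy), C4=C5 (alkene), C6 (ketone) and C7 (exocyclic CH2). Sugar intermediates keep carbohydrate numbering; target C7, C1, C2, C3, C4, C5, C6 correspond to sugar C1, C2, C3, C4, C5, C6, C7.

## The problem

2-O-Acetylzeylenone (19) is a cyclohexenone in which every ring carbon is functionalised: C1 is a fully substituted carbinol carrying the benzoyloxymethyl carbon C7, C2 bears an acetate, C3 an allylic benzoate, C4=C5 is the enone double bond and C6 the ketone. The three stereocentres are contiguous, with the C1 oxygen cis to the C2 acetate and the C3 benzoate trans to it, (1S,2S,3R) in this numbering. C2 and C3 form an ordinary trans-diol pair of the kind sugars supply. C1 has no hydrogen and lies next to the ketone, so it must be built, and the surest way is to form a bond to C1 intramolecularly under the control of a centre tied to C2 and C3. Four oxygens carry two benzoates, one acetate and one free tertiary hydroxyl, so acyl migration between neighbours must at every stage be either impossible or the intended reaction. The finished molecule is a γ-acyloxy enone and an α-ketol: base eliminates carboxylate and aromatises the ring, so the enone must come last and no alkoxide or organometallic reagent may meet the esters. The opening is that C7(=O)–C1–C6–C5=C4, with C7 written as an aldehyde, is a γ,δ-unsaturated carbonyl unit, the retron of a Claisen rearrangement. Running it backwards breaks C1–C6, joins C4 to the C7 oxygen and turns the carbocycle into a dihydropyran whose chain C7–C1–C2–C3–C4–C5 is C1–C6 of a 2-oxygenated D-glucal, with C2 and C3 already in the D-gluco configuration and C5=C6 as a vinyl group on the ring carbon next to oxygen.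

## Retrosynthesis

19 from 18. The C6=O bond is removed and the ketone is traced to the allylic methylene of cyclohexene 18. Carrying an oxygen on C6 through the ring construction would need a hetero-substituted vinyl group made from a base-sensitive aldehyde. Oxidising last also keeps the enone, the most fragile function, out of all earlier steps. The forward reaction must oxidise C6 and not the C3/C4 side of the allyl system, under neutral conditions.

18 from 17 from 16. The acetyl C–O bond at C2 is cut, then the benzyl ether that masks this oxygen in 16. An ester on this oxygen (sugar O3) would be an allylic ester of a 2-acyloxyglycal during the thermal step, where 1,3-acyloxy shift with loss of configuration is known. A benzyl ether cannot shift, and it also leaves only one possible acyl donor in the benzoyl transfer below. The forward steps ask for debenzylation without hydrogenation of the alkene and for acetylation of a secondary hydroxyl beside a tertiary one.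

16 from 14 (through 15). The primary benzoate on the C7 oxygen is traced to the tertiary benzoate on C1, and the C7 carbinol to an aldehyde. Benzoylating a diol separately would cost steps; here the enol benzoate that the glycal chemistry requires anyway becomes the C7 benzoate by a 1,2-shift. The forward reaction needs a hydride that spares esters and a migration that runs downhill from tertiary to primary oxygen.

14 from 13. The C1–C6 bond is cut and C4 is rejoined to the aldehyde oxygen. Cutting C3–C4 instead would create C3 under reagent control, and a two-bond cycloaddition cut would have to control four centres at once. This cut leaves C1 as the only new centre and sets it within a ring. The precursor 13 is a pyranoid glycal with the carbons of a hexose plus one. The forward reaction is purely thermal, so 13 must carry no group that moves on heating.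

13 from 11 and 12; 11 from 10 from 9. The C6=C7 double bond (sugar numbering) is cut to aldehyde 11 and the one-carbon unit dibromomethane 12; 11 comes from primary alcohol 10 and that from silyl ether 9. A basic ylide would attack the enol benzoate and trigger β-elimination of the C4 benzoate, so the forward methylenation must be non-basic.

9 from 8 from 7. The enol double bond is opened to glycosyl bromide 8 by adding HBr back, and the anomeric bromide is traced to the phenylthio group of 7. A 2-O-benzoyl glycosyl bromide gives the 2-benzoyloxy glycal directly on elimination; 2-alkoxy glycals have no comparably reliable preparation. A thioglycoside is the better bromide precursor than an anomeric ester: it is inert through all the protecting-group steps and is exchanged for bromide by bromine without the protic acid that would endanger the silyl and benzyl ethers.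

7 from 5 and 3 (through 6); 5 from 4; 4 from 2 and 3; 2 from 1. The two benzoyl groups, the silyl group and the benzyl group are removed in turn, each from a position that is the only one open at that stage.
- The benzylidene acetal of 1 leaves only O2 and O3 free, and O3 is benzylated selectively through the stannylene acetal.
- The one remaining hydroxyl, O2, takes the first benzoyl group from benzoyl chloride 3.
- Acetal hydrolysis frees O4 and O6; the primary O6 is silylated and O4 takes the second benzoyl group.
- No stereocentre is made in this part, and every acyl group is introduced onto a single free hydroxyl.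

## Roads not taken

Alternative 1: The cut is the C2–O bond. The para-quinol A2 would be esterified at its tertiary hydroxyl by an arylboronic acid, and the remaining B–OH would add to one of the two enantiotopic enone double bonds under a chiral amine–thiourea catalyst, giving the cis-fused boronate A1 with C1 and C2 set together.
- Merits: a very short, catalytic asymmetric entry to the carbocycle from an aromatic precursor, with the cis C1/C2 relationship guaranteed by the five-membered boronate.
- Weak points: in A1 the carbonyl sits para to C1, at the carbon that is C4 of 19, and the carbon that must carry the C3 benzoate is a methylene. Reaching 19 needs an oxygen introduced at C3 trans to C2, then a 1,3-transposition of the enone so that the carbonyl ends next to C1. That transposition runs through reduction, allylic shift and re-oxidation, or through an epoxy ketone and hydrazine, on a substrate that by then carries base-sensitive esters.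
- Comparison: A1 is reached in far fewer steps than 14, and without the nine protecting-group and adjustment steps that precede ring formation in the chosen plan; in that respect it is better. The chosen plan sets against this that its ring-forming step delivers C2, C3 and the C4=C5 double bond correctly and leaves only C6 at the wrong oxidation level, and that absolute configuration comes from the starting sugar and not from a catalyst-controlled desymmetrisation.

Alternative 2: Two ring bonds, C1–C6 and C2–C3, are cut in the Diels–Alder sense. The dioxygenated diene A5 and the formyl-substituted vinylene carbonate A4 would combine under a chiral oxazaborolidinium Lewis acid to give adduct A3.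
- Merits: convergent; all six ring carbons, four stereocentres, the C4=C5 double bond and the C6 oxygen arrive in one step. On paper this is the shortest road, and it needs no C–H oxidation, which is the least secure step of the chosen plan.
- Weak points: A4 is not an available compound, and as an α-oxygenated enal and enol carbonate at once its stability is doubtful. The target needs the C3 benzoate trans to the C2 oxygen, that is formyl endo and carbonate exo, while α-substituted enals under this kind of Lewis acid usually place the formyl group exo. Regiochemistry rests on the silyloxy group out-donating the benzoyloxy group, and enantiofacial control on an untried dienophile is unproven. After the cycloaddition the carbonate must still be opened so that C1 stays free, C2 becomes acetate and C7 benzoate.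
- Comparison: the chosen plan is longer, but each of its stereocentres is either bought or fixed by an intramolecular constraint, and all of its building blocks exist.

Alternative 3: The cut is C3–C4. The (Z)-β-iodoenone aldehyde A7 would be closed with CrCl2 and catalytic NiCl2 under Nozaki–Hiyama–Kishi conditions, the vinylmetal at C4 adding to the C3 aldehyde to give A6, with the C1/C2 diol held as an acetonide.
- Merits: enone and C4=C5 arrive complete, and the end-game (benzoylation of the C3 hydroxyl, acetonide removal, acetylation at C2) is short and free of C–H oxidation. Here this road is better than the chosen plan.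
- Weak points: C3 is created in the ring closure, and whether its hydroxyl ends trans to the C2 oxygen depends on the conformation of a ring closing onto a cis-fused dioxolane, which cannot be predicted with confidence. A7 combines an epimerisable α-oxygenated aldehyde with a β-iodoenone that behaves as a vinylogous acyl iodide, open to addition–elimination and Z/E isomerisation. Building A7 with a tertiary carbinol of defined configuration from a branched-chain sugar needs two separate chain extensions at the quaternary carbon and is at least as long as the route to 13.
- Comparison: the chosen plan creates no stereocentre under reagent control and closes its ring by a reaction type with direct precedent on vinyl glycals; it pays with a final allylic oxidation.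

Key step: step 10

Remark on the chemistry: the benzylidene-protected thioglucoside 1 is taken to be a catalogue compound.

## Route

Step 1
Reactants: 1 phenyl 4,6-O-benzylidene-1-thio-β-D-glucopyranoside
Product: 2 phenyl 3-O-benzyl-4,6-O-benzylidene-1-thio-β-D-glucopyranoside
Conditions: Bu2SnO, toluene, reflux (−H2O); then BnBr, CsF, DMF, rt
Reagents that add atoms: benzyl bromide, BrCc1ccccc1
Why: Stannylene-acetal-mediated regioselective O-alkylation: the 2,3-O-dibutylstannylene of a 4,6-O-benzylidene β-thioglucoside is alkylated preferentially at O3, since O2 is deactivated by the adjacent anomeric carbon. No stereocentre is touched, and any 2-O-benzyl isomer is removed by chromatography.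

Step 2
Reactants: 2 phenyl 3-O-benzyl-4,6-O-benzylidene-1-thio-β-D-glucopyranoside; 3 benzoyl chloride
Product: 4 phenyl 2-O-benzoyl-3-O-benzyl-4,6-O-benzylidene-1-thio-β-D-glucopyranoside
Conditions: BzCl (1.3 equiv), pyridine, DMAP (cat.), CH2Cl2, 0 °C → rt
Reagents that add atoms: none
Why: Nucleophile-catalysed acylation of the only free hydroxyl (O2); this benzoate later becomes the enol ester of the glycal and finally the C7 benzoate of the target.

Step 3
Reactants: 4 phenyl 2-O-benzoyl-3-O-benzyl-4,6-O-benzylidene-1-thio-β-D-glucopyranoside
Product: 5 phenyl 2-O-benzoyl-3-O-benzyl-1-thio-β-D-glucopyranoside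
Conditions: AcOH/H2O (4:1), 70 °C
Reagents that add atoms: none
Why: Acid-catalysed acetal hydrolysis frees O4 and O6 while the benzoate, the benzyl ether and the thioglycoside are stable; water supplies only hydrogen to 5, its oxygen leaving in benzaldehyde. The O2 benzoate cannot migrate because its only neighbour, O3, is an ether.

Step 4
Reactants: 5 phenyl 2-O-benzoyl-3-O-benzyl-1-thio-β-D-glucopyranoside; 3 benzoyl chloride
Product: 7 phenyl 2,4-di-O-benzoyl-3-O-benzyl-6-O-(tert-butyldiphenylsilyl)-1-thio-β-D-glucopyranoside, via 6-O-silyl alcohol 6 (not isolated)
Conditions: TBDPSCl (1.1 equiv), pyridine, 0 °C → rt; then BzCl (1.5 equiv), DMAP (cat.), rt → 40 °C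
Reagents that add atoms: tert-butyl(chloro)diphenylsilane, CC(C)(C)[Si](Cl)(c1ccccc1)c1ccccc1
Why: Regioselective silylation: the bulky silyl chloride takes the primary hydroxyl (O6), and the one remaining secondary hydroxyl (O4) is then benzoylated in the same flask by nucleophile-catalysed acylation.

Step 5
Reactants: 7 phenyl 2,4-di-O-benzoyl-3-O-benzyl-6-O-(tert-butyldiphenylsilyl)-1-thio-β-D-glucopyranoside
Product: 8 2,4-di-O-benzoyl-3-O-benzyl-6-O-(tert-butyldiphenylsilyl)-α-D-glucopyranosyl bromide
Conditions: Br2 (1.05 equiv), CH2Cl2, 0 °C, dark; evaporation, rapid filtration through silica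
Reagents that add atoms: bromine, BrBr
Why: Thiophilic activation of the thioglycoside: bromine forms a bromosulfonium ion that leaves as the sulfenyl bromide, and the 2-O-benzoyl-stabilised acyloxonium ion is captured by bromide, equilibrating to the axial α-bromide (anomeric effect). No protic acid is present, so the benzyl and silyl ethers survive, and the sulfenyl bromide is removed before the glycal is made.

Step 6
Reactants: 8 2,4-di-O-benzoyl-3-O-benzyl-6-O-(tert-butyldiphenylsilyl)-α-D-glucopyranosyl bromide
Product: 9 1,5-anhydro-2,4-di-O-benzoyl-3-O-benzyl-6-O-(tert-butyldiphenylsilyl)-D-arabino-hex-1-enitol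
Conditions: DBU, DMF, 0 °C → rt
Reagents that add atoms: none
Why: E2 elimination of HBr from the axial bromide and the anti-periplanar axial H2, the standard route from acylated glycosyl bromides to 2-acyloxyglycals; the benzoate stays on O2 as the enol ester.

Step 7
Reactants: 9 1,5-anhydro-2,4-di-O-benzoyl-3-O-benzyl-6-O-(tert-butyldiphenylsilyl)-D-arabino-hex-1-enitol
Product: 10 1,5-anhydro-2,4-di-O-benzoyl-3-O-benzyl-D-arabino-hex-1-enitol
Conditions: HF·pyridine, THF/pyridine, 0 °C → rt
Reagents that add atoms: none
Why: Fluoride-driven desilylation in a buffered, weakly acidic medium, which avoids O4 → O6 benzoyl migration and leaves the electron-poor enol benzoate intact.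

Step 8
Reactants: 10 1,5-anhydro-2,4-di-O-benzoyl-3-O-benzyl-D-arabino-hex-1-enitol
Product: 11 1,5-anhydro-2,4-di-O-benzoyl-3-O-benzyl-D-arabino-hex-1-enodialdose (the C6 aldehyde of 10)
Conditions: Dess–Martin periodinane, CH2Cl2, 0 °C → rt
Reagents that add atoms: none
Why: Dess–Martin oxidation of the primary alcohol under neutral conditions. The α-alkoxy-β-benzoyloxy aldehyde is taken on crude so that silica or base does not induce β-elimination.

Step 9
Reactants: 11 1,5-anhydro-2,4-di-O-benzoyl-3-O-benzyl-D-arabino-hex-1-enodialdose; 12 dibromomethane
Product: 13 1,5-anhydro-2,4-di-O-benzoyl-3-O-benzyl-6,7-dideoxy-D-arabino-hepta-1,6-dienitol (the 5-vinyl glycal)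
Conditions: Zn, CH2Br2, TiCl4, THF (reagent pre-formed at 0 °C); then 11, CH2Cl2, 0 °C → rt
Reagents that add atoms: none
Why: Lombardo methylenation: the zinc/titanium methylene reagent from 12 is non-basic and attacks aldehydes but not esters. The C5 stereocentre beside the carbonyl is therefore not epimerised and the benzoates are untouched.

Step 10
Reactants: 13 1,5-anhydro-2,4-di-O-benzoyl-3-O-benzyl-6,7-dideoxy-D-arabino-hepta-1,6-dienitol
Product: 14 (1R,5R,6S)-1,5-bis(benzoyloxy)-6-(benzyloxy)cyclohex-3-ene-1-carbaldehyde
Conditions: 1,2-dichlorobenzene (0.02 M, degassed), 2,6-di-tert-butyl-4-methylpyridine (0.2 equiv), sealed tube, 230 °C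
Reagents that add atoms: none
Why: The enol ether C2=C1–O5 and the allylic unit C5–C6=C7 of 13 form an allyl vinyl ether that undergoes a concerted, suprafacial [3,3] sigmatropic shift; the closest known reaction type is the thermal Claisen rearrangement of 5-vinyl glycals (2-vinyl-3,4-dihydro-2H-pyrans) to cyclohex-3-ene-1-carbaldehydes. Because both ends hang on the pyran, the six atoms can only meet in a boat-like array reached from the inverted 5H4 half-chair with the vinyl group axial, which is why a temperature above 200 °C is needed. The carbocycle closes as sugar C2 bonds to C7 while C5–O5 breaks, a pericyclic pyran-to-cyclohexene ring switch through a transition state shaped like a 2-oxabicyclo[2.2.2]octene, and formation of the aldehyde C=O drives it. The one new stereocentre, the quaternary C1 of 14, is controlled by sugar C5: the vinyl terminus can reach only the face of the enol double bond on which it stands, so the C1 benzoate ends cis to the C2 oxygen. Sugar C3 and C4 are spectators and become C2 and C3 unchanged. The selectivity needed is chemoselectivity against other thermal reactions: the oxygen on sugar C3 is an ether, which cannot undergo the allylic 1,3-acyloxy shift and epimerisation that an ester at this position of a 2-acyloxyglycal undergoes on heating, and the hindered pyridine base, dilution and exclusion of air keep acid-catalysed loss of benzoic acid from 14 in check.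

Step 11
Reactants: 14 (1R,5R,6S)-1,5-bis(benzoyloxy)-6-(benzyloxy)cyclohex-3-ene-1-carbaldehyde
Product: 16 [(1S,5R,6S)-5-(benzoyloxy)-6-(benzyloxy)-1-hydroxycyclohex-3-en-1-yl]methyl benzoate, via primary alcohol 15 (not isolated)
Conditions: NaBH4, THF/MeOH (4:1), −20 → 0 °C; then DBU (0.2 equiv), CH2Cl2, rt
Reagents that add atoms: none
Why: Borohydride reduces the aldehyde and spares the esters at low temperature. Base then catalyses a 1,2 O→O benzoyl shift through a five-membered spiro orthoacid, from the hindered tertiary oxygen to the primary one, which is thermodynamically downhill. With a benzyl ether on C2 there is no other acyl donor in reach, and no bond to C1 is broken, so its configuration is kept.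

Step 12
Reactants: 16 [(1S,5R,6S)-5-(benzoyloxy)-6-(benzyloxy)-1-hydroxycyclohex-3-en-1-yl]methyl benzoate
Product: 17 [(1S,5R,6S)-5-(benzoyloxy)-1,6-dihydroxycyclohex-3-en-1-yl]methyl benzoate
Conditions: BCl3, C6HMe5, CH2Cl2, −78 °C; MeOH quench
Reagents that add atoms: none
Why: Lewis-acid debenzylation with pentamethylbenzene as benzyl-cation scavenger cleaves the ether at low temperature. Benzoates and the ring alkene survive, whereas hydrogenolysis would saturate the double bond.

Step 13
Reactants: 17 [(1S,5R,6S)-5-(benzoyloxy)-1,6-dihydroxycyclohex-3-en-1-yl]methyl benzoate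
Product: 18 [(1S,5R,6S)-6-(acetyloxy)-5-(benzoyloxy)-1-hydroxycyclohex-3-en-1-yl]methyl benzoate
Conditions: Ac2O, pyridine, 0 °C → rt
Reagents that add atoms: acetic anhydride, CC(=O)OC(C)=O
Why: Selective O-acylation: the secondary C2 hydroxyl is acetylated, while the hindered tertiary C1 hydroxyl does not react without a stronger acyl-transfer catalyst. Acetylation is faster than benzoyl migration between the trans-disposed O3 and O2.

Step 14
Reactants: 18 [(1S,5R,6S)-6-(acetyloxy)-5-(benzoyloxy)-1-hydroxycyclohex-3-en-1-yl]methyl benzoate
Product: 19 2-O-acetylzeylenone, [(1S,5R,6S)-6-(acetyloxy)-5-(benzoyloxy)-1-hydroxy-2-oxocyclohex-3-en-1-yl]methyl benzoate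
Conditions: Rh2(cap)4 (dirhodium tetrakis(caprolactamate), 1 mol%), t-BuOOH (70% aq.), ClCH2CH2Cl, 40 °C
Reagents that add atoms: tert-butyl hydroperoxide, CC(C)(C)OO
Why: Allylic C–H oxidation by the dirhodium caprolactamate/tert-butylperoxyl radical chain should convert the ring methylene C6 into the conjugated ketone. The only other allylic hydrogen, on C3, is deactivated by its benzoate. The medium is neutral, so the γ-acyloxy enone, the α-ketol and the acyl pattern survive.

## Compound list

1 | phenyl 4,6-O-benzylidene-1-thio-β-D-glucopyranoside ((R)-acetal, phenyl equatorial) | c1ccccc1[C@@H]2OC[C@H]3O[C@@H](Sc4ccccc4)[C@H](O)[C@@H](O)[C@@H]3O2 | starting material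
2 | phenyl 3-O-benzyl-4,6-O-benzylidene-1-thio-β-D-glucopyranoside | c1ccccc1[C@@H]2OC[C@H]3O[C@@H](Sc4ccccc4)[C@H](O)[C@@H](OCc4ccccc4)[C@@H]3O2 | intermediate
3 | benzoyl chloride | O=C(Cl)c1ccccc1 | starting material
4 | phenyl 2-O-benzoyl-3-O-benzyl-4,6-O-benzylidene-1-thio-β-D-glucopyranoside | c1ccccc1[C@@H]2OC[C@H]3O[C@@H](Sc4ccccc4)[C@H](OC(=O)c4ccccc4)[C@@H](OCc4ccccc4)[C@@H]3O2 | intermediate
5 | phenyl 2-O-benzoyl-3-O-benzyl-1-thio-β-D-glucopyranoside | OC[C@H]1O[C@@H](Sc2ccccc2)[C@H](OC(=O)c2ccccc2)[C@@H](OCc2ccccc2)[C@@H]1O | intermediate
6 | phenyl 2-O-benzoyl-3-O-benzyl-6-O-(tert-butyldiphenylsilyl)-1-thio-β-D-glucopyranoside | CC(C)(C)[Si](OC[C@H]1O[C@@H](Sc2ccccc2)[C@H](OC(=O)c2ccccc2)[C@@H](OCc2ccccc2)[C@@H]1O)(c1ccccc1)c1ccccc1 | intermediate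
7 | phenyl 2,4-di-O-benzoyl-3-O-benzyl-6-O-(tert-butyldiphenylsilyl)-1-thio-β-D-glucopyranoside | CC(C)(C)[Si](OC[C@H]1O[C@@H](Sc2ccccc2)[C@H](OC(=O)c2ccccc2)[C@@H](OCc2ccccc2)[C@@H]1OC(=O)c1ccccc1)(c1ccccc1)c1ccccc1 | intermediate
8 | 2,4-di-O-benzoyl-3-O-benzyl-6-O-(tert-butyldiphenylsilyl)-α-D-glucopyranosyl bromide | CC(C)(C)[Si](OC[C@H]1O[C@H](Br)[C@H](OC(=O)c2ccccc2)[C@@H](OCc2ccccc2)[C@@H]1OC(=O)c1ccccc1)(c1ccccc1)c1ccccc1 | intermediate
9 | 1,5-anhydro-2,4-di-O-benzoyl-3-O-benzyl-6-O-(tert-butyldiphenylsilyl)-D-arabino-hex-1-enitol | CC(C)(C)[Si](OC[C@H]1OC=C(OC(=O)c2ccccc2)[C@@H](OCc2ccccc2)[C@@H]1OC(=O)c1ccccc1)(c1ccccc1)c1ccccc1 | intermediate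
10 | 1,5-anhydro-2,4-di-O-benzoyl-3-O-benzyl-D-arabino-hex-1-enitol | OC[C@H]1OC=C(OC(=O)c2ccccc2)[C@@H](OCc2ccccc2)[C@@H]1OC(=O)c1ccccc1 | intermediate
11 | 1,5-anhydro-2,4-di-O-benzoyl-3-O-benzyl-D-arabino-hex-1-enodialdose (C6 aldehyde of 10) | O=C[C@H]1OC=C(OC(=O)c2ccccc2)[C@@H](OCc2ccccc2)[C@@H]1OC(=O)c1ccccc1 | intermediate
12 | dibromomethane | BrCBr | starting material
13 | 1,5-anhydro-2,4-di-O-benzoyl-3-O-benzyl-6,7-dideoxy-D-arabino-hepta-1,6-dienitol | C=C[C@H]1OC=C(OC(=O)c2ccccc2)[C@@H](OCc2ccccc2)[C@@H]1OC(=O)c1ccccc1 | intermediate
14 | (1R,5R,6S)-1,5-bis(benzoyloxy)-6-(benzyloxy)cyclohex-3-ene-1-carbaldehyde | O(Cc1ccccc1)[C@H]1[C@H](OC(=O)c2ccccc2)C=CC[C@]1(OC(=O)c1ccccc1)C=O | intermediate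
15 | (1S,5R,6S)-5-(benzoyloxy)-6-(benzyloxy)-1-(hydroxymethyl)cyclohex-3-en-1-yl benzoate | O(Cc1ccccc1)[C@H]1[C@H](OC(=O)c2ccccc2)C=CC[C@]1(OC(=O)c1ccccc1)CO | intermediate
16 | [(1S,5R,6S)-5-(benzoyloxy)-6-(benzyloxy)-1-hydroxycyclohex-3-en-1-yl]methyl benzoate | O(Cc1ccccc1)[C@H]1[C@H](OC(=O)c2ccccc2)C=CC[C@]1(O)COC(=O)c1ccccc1 | intermediate
17 | [(1S,5R,6S)-5-(benzoyloxy)-1,6-dihydroxycyclohex-3-en-1-yl]methyl benzoate | O[C@H]1[C@H](OC(=O)c2ccccc2)C=CC[C@]1(O)COC(=O)c1ccccc1 | intermediate
18 | [(1S,5R,6S)-6-(acetyloxy)-5-(benzoyloxy)-1-hydroxycyclohex-3-en-1-yl]methyl benzoate | CC(=O)O[C@H]1[C@H](OC(=O)c2ccccc2)C=CC[C@]1(O)COC(=O)c1ccccc1 | intermediate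
19 | 2-O-acetylzeylenone, [(1S,5R,6S)-6-(acetyloxy)-5-(benzoyloxy)-1-hydroxy-2-oxocyclohex-3-en-1-yl]methyl benzoate | CC(=O)O[C@H]1[C@H](OC(=O)c2ccccc2)C=CC(=O)[C@]1(O)COC(=O)c1ccccc1 | target

## Step count and least certain steps

Total: 14 steps from 1. The route is linear, so the longest linear sequence is also 14 steps.

Step 10 (key step). The boat transition state may demand a temperature at which the newly formed tertiary benzoate of 14 loses benzoic acid by ester pyrolysis, followed by aromatisation; the electron-poor enol benzoate may also slow the shift relative to ether-substituted vinyl glycals. Short heating times in a microwave or flow reactor are the first adjustment. The fallback changes the mode of activation from a thermal pericyclic shift to a charge-accelerated rearrangement on a stoichiometric Lewis acid. Compound 13 is treated with an excess of methylaluminium bis(4-bromo-2,6-di-tert-butylphenoxide), MeAl(OC6H2-4-Br-2,6-tBu2)2, in CH2Cl2 at −78 → −20 °C. Coordination at the ring oxygen polarises the C5–O bond and lets the same C–C bond form at low temperature; organoaluminium-promoted Claisen rearrangement of allyl vinyl ethers is a known reaction type. The excess is needed because the benzoate carbonyls also bind the reagent. The fallback sets out from 13 and comes back at 14; it makes no new compound (F0).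

Step 14. The likely failure is poor regioselectivity of oxygen transfer. The allyl radical formed by hydrogen abstraction at C6 is delocalised over C4–C5–C6, and C6 is flanked by the quaternary C1, so oxygen may be delivered to C4 and give the transposed enone; abstraction of the C3 hydrogen is a second drain. The fallback uses a pericyclic path that cannot transpose. SeO2 with t-BuOOH in CH2Cl2 (or SeO2 in dioxane at 80 °C) effects an ene reaction followed by a [2,3] shift, which places the oxygen on the carbon that loses hydrogen and returns the double bond to C4=C5. This gives the allylic alcohol [(1R,5R,6S)-6-(acetyloxy)-5-(benzoyloxy)-1,2-dihydroxycyclohex-3-en-1-yl]methyl benzoate F1 as either carbinol epimer. Dess–Martin oxidation of F1 then gives the enone. The fallback sets out from 18 and comes back at 19.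

Step 9. Aldehyde 11 carries a benzoate β to the carbonyl and an ether oxygen α to it. Loss of benzoic acid to the conjugated enal, and reductive pinacol-type coupling at the low-valent titanium centre, can both consume it before methylenation. The fallback is a two-operation Peterson olefination. Me3SiCH2MgCl with CeCl3 in THF at −78 °C adds to the aldehyde only and gives the β-hydroxysilane 1,5-anhydro-2,4-di-O-benzoyl-3-O-benzyl-7-deoxy-7-(trimethylsilyl)-D-arabino-hept-1-enitol F2 (mixture at C6). BF3·OEt2 in CH2Cl2 at −20 °C then induces anti-elimination of trimethylsilanol to the vinyl group. The fallback sets out from 11 and comes back at 13.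

Step 5. The glycosyl bromide is moisture-sensitive, and it must be freed from the electrophilic sulfenyl bromide before the glycal is formed; hydrolysis at the anomeric carbon during that handling, or carry-over of the sulfur electrophile into step 6, is the likely loss. The fallback separates removal of the thio group from introduction of bromide. N-Bromosuccinimide in wet acetone at 0 °C hydrolyses the thioglycoside to the hemiacetal 2,4-di-O-benzoyl-3-O-benzyl-6-O-(tert-butyldiphenylsilyl)-D-glucopyranose F3, which is purified. Oxalyl bromide with catalytic DMF in CH2Cl2 at 0 °C then converts F3 into the bromide with only volatile co-products. The fallback sets out from 7 and comes back at 8.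

Step 12. The Lewis acid may ionise the allylic benzoate or the tertiary carbinol, and the freed C2 hydroxyl may accept the C3 benzoyl group during the quench. The fallback is oxidative debenzylation: DDQ in wet CH2Cl2 under visible-light irradiation oxidises the benzylic position and releases the alcohol with benzaldehyde, with no Lewis acid present. The fallback sets out from 16 and comes back at 17; it makes no new compound (F0).

## Further compounds

F0 | step 10 | none | none
F1 | step 14 | [(1R,5R,6S)-6-(acetyloxy)-5-(benzoyloxy)-1,2-dihydroxycyclohex-3-en-1-yl]methyl benzoate (either C2-carbinol epimer) | CC(=O)O[C@H]1[C@H](OC(=O)c2ccccc2)C=CC(O)[C@]1(O)COC(=O)c1ccccc1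
F2 | step 9 | 1,5-anhydro-2,4-di-O-benzoyl-3-O-benzyl-7-deoxy-7-(trimethylsilyl)-D-arabino-hept-1-enitol (C6 epimers) | C[Si](C)(C)CC(O)[C@H]1OC=C(OC(=O)c2ccccc2)[C@@H](OCc2ccccc2)[C@@H]1OC(=O)c1ccccc1
F3 | step 5 | 2,4-di-O-benzoyl-3-O-benzyl-6-O-(tert-butyldiphenylsilyl)-D-glucopyranose | CC(C)(C)[Si](OC[C@H]1OC(O)[C@H](OC(=O)c2ccccc2)[C@@H](OCc2ccccc2)[C@@H]1OC(=O)c1ccccc1)(c1ccccc1)c1ccccc1
F0 | step 12 | none | none
A1 | alternative 1 | cis-fused phenylboronate of 4,5-dihydroxy-4-(benzoyloxymethyl)cyclohex-2-enone | c1ccc(cc1)B1O[C@H]2CC(=O)C=C[C@@]2(COC(=O)c2ccccc2)O1
A2 | alternative 1 | 4-(benzoyloxymethyl)-4-hydroxycyclohexa-2,5-dienone | O=C1C=CC(O)(COC(=O)c2ccccc2)C=C1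
A3 | alternative 2 | cyclohexene 1,2-carbonate with C1 formyl, C3 benzoate and C6 tert-butyldimethylsilyl ether | O=C1O[C@H]2[C@H](OC(=O)c3ccccc3)C=C[C@H](O[Si](C)(C)C(C)(C)C)[C@@]2(C=O)O1
A4 | alternative 2 | 2-oxo-1,3-dioxole-4-carbaldehyde | O=CC1=COC(=O)O1
A5 | alternative 2 | (1E,3E)-1-(benzoyloxy)-4-(tert-butyldimethylsilyloxy)buta-1,3-diene | O=C(O/C=C/C=C/O[Si](C)(C)C(C)(C)C)c1ccccc1
A6 | alternative 3 | 1,2-O-isopropylidene-3-debenzoylzeylenone | CC1(C)O[C@H]2[C@H](O)C=CC(=O)[C@@]2(COC(=O)c3ccccc3)O1
A7 | alternative 3 | (Z)-β-iodoenone aldehyde with the C1/C2 diol as acetonide | CC1(C)O[C@@H](C=O)[C@@](COC(=O)c2ccccc2)(C(=O)/C=C\I)O1
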